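**Retrosynthetic overview**

1. Target 30 ⇐ silyl ether 29 ⇐ macrocyclic secondary boronic ester 19 + (Z)-alkenyl iodide 25, joined by Zweifel olefination (C14–C15 bond with retention at C14, (E)-C15=C16).
2. 19 ⇐ acyclic, achiral bromo boronate 16 + vinylmagnesium chloride 17 by an enantioselective ring-closing conjunctive cross-coupling. One operation forms C13–C14, C1–C2, the 14-membered ring (the only ring) and the C14 stereocentre.
3. Enabling feature: in the 14-membered ring the methine C14 lies between ring CH2 C13 and ring CH2 C1, and C1 is bonded to the sp2 carbon C2 of the (Z)-C2=C3(Me) alkene. This R–CH(X)–CH2–C(sp2) pattern is what a migrating alkyl group, a B-vinyl unit and an alkenyl halide give; the exocyclic group on C14 is attached through an sp2 carbon, so X = B can be converted into it.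
4. 16 ⇐ HWE olefination (C6=C7) of (Z)-bromo aldehyde 5 with phosphonate 8, then SeO2 oxidation of the terminal (E)-methyl (C12), Appel bromination and deborylative alkylation with CH2(Bpin)2 (C13). 5 ⇐ pent-4-yn-1-ol by net anti-carboalumination.
5. 25 ⇐ but-2-yn-1-ol by trans-hydroalumination/iodination, bromination and Cu-catalysed coupling with 2-methylpropenyl Grignard reagent.

Key step: step 10

Numbering used in the text: ring C1–C14 (C14 = stereocentre; C1 = its ring CH2 neighbour leading to C2=C3(Me); C7 carries CH2OH; C11 carries Me); side chain C15–C19.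

Assumption: the facial selectivity of the Pd/Mandyphos catalyst in the ring-closing mode is taken to follow the intermolecular reaction; the ligand antipode is chosen so that C14 of 19 is R, and the other antipode is used if the sense proves opposite.

**Route**

Step 1
Reactants: 1 pent-4-yn-1-ol
Product: 4 (4Z)-5-bromo-4-methylpent-4-en-1-ol, via (E)-alkenylalane 2 (not isolated), via cyclic (Z)-alkenylalane 3 (not isolated)
Conditions: Me3Al (3 equiv), Cp2ZrCl2 (0.25 equiv), (CH2Cl)2, 0 °C → rt; then reflux; then NBS, THF, −30 → 0 °C; aq. work-up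
Reagents that add atoms: trimethylaluminium C[Al](C)C; N-bromosuccinimide O=C1CCC(=O)N1Br
Why: Zr-catalysed Negishi carboalumination adds Me–Al syn across the alkyne, heating lets the alkenylalane isomerise to the O–Al chelate (net anti-carbometallation), and stereoretentive brominolysis of the C–Al bond should place Br cis to the chain (Z).

Step 2
Reactants: 4 (4Z)-5-bromo-4-methylpent-4-en-1-ol
Product: 5 (4Z)-5-bromo-4-methylpent-4-enal
Conditions: TEMPO (10 mol%), PhI(OAc)2 (1.1 equiv), CH2Cl2, rt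
Reagents that add atoms: none
Why: oxoammonium (TEMPO) oxidation of a primary alcohol stops at the aldehyde and leaves the alkenyl bromide untouched.

Step 3
Reactants: 6 triethyl phosphonoacetate; 7 5-bromo-2-methylpent-2-ene
Product: 8 ethyl 2-(diethoxyphosphoryl)-6-methylhept-5-enoate (racemic)
Conditions: NaH, DMF, 0 °C; then 7, NaI (cat.), 60 °C
Reagents that add atoms: none
Why: SN2 C-alkylation of the sodium salt of the phosphonoacetate with a primary bromide.

Step 4
Reactants: 8 ethyl 2-(diethoxyphosphoryl)-6-methylhept-5-enoate; 5 (4Z)-5-bromo-4-methylpent-4-enal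
Product: 9 ethyl (2E,6Z)-7-bromo-6-methyl-2-(4-methylpent-3-en-1-yl)hepta-2,6-dienoate
Conditions: NaH, THF, 0 °C; then 5, 0 °C → rt
Reagents that add atoms: none
Why: Horner–Wadsworth–Emmons olefination of an unbranched aldehyde with an α-alkyl phosphonoacetate should favour the (E)-enoate (ester trans to the C5 chain), which sets the C6=C7 geometry; any (Z)-isomer is removed by chromatography.

Step 5
Reactants: 9 ethyl (2E,6Z)-7-bromo-6-methyl-2-(4-methylpent-3-en-1-yl)hepta-2,6-dienoate
Product: 10 (2E,6Z)-7-bromo-6-methyl-2-(4-methylpent-3-en-1-yl)hepta-2,6-dien-1-ol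
Conditions: DIBAL-H (2.5 equiv), CH2Cl2, −78 °C; Rochelle salt work-up
Reagents that add atoms: none
Why: DIBAL-H 1,2-reduction of an enoate to the allylic alcohol, to which alkenyl bromide and isolated alkenes are inert at −78 °C.

Step 6
Reactants: 10 (2E,6Z)-7-bromo-6-methyl-2-(4-methylpent-3-en-1-yl)hepta-2,6-dien-1-ol
Product: 11 {[(2E,6Z)-7-bromo-6-methyl-2-(4-methylpent-3-en-1-yl)hepta-2,6-dien-1-yl]oxy}(tert-butyl)dimethylsilane
Conditions: TBSCl, imidazole, DMF, rt
Reagents that add atoms: tert-butyldimethylsilyl chloride CC(C)(C)[Si](C)(C)Cl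
Why: imidazole-promoted silylation of a primary alcohol.

Step 7
Reactants: 11 {[(2E,6Z)-7-bromo-6-methyl-2-(4-methylpent-3-en-1-yl)hepta-2,6-dien-1-yl]oxy}(tert-butyl)dimethylsilane
Product: 12 (2E,6E,10Z)-11-bromo-6-({[tert-butyl(dimethyl)silyl]oxy}methyl)-2,10-dimethylundeca-2,6,10-trien-1-ol
Conditions: SeO2 (0.3 equiv), t-BuOOH (3 equiv), salicylic acid (0.1 equiv), CH2Cl2, 0 °C → rt, stopped at partial conversion (11 recycled)
Reagents that add atoms: tert-butyl hydroperoxide CC(C)(C)OO (terminal oxidant; oxygen relayed by catalytic selenium dioxide O=[Se]=O)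
Why: SeO2/t-BuOOH allylic oxidation (ene reaction then [2,3]-sigmatropic shift) should attack the most electron-rich terminal Me2C=CH alkene at its (E)-methyl group, which gives the (E)-allylic alcohol and so the C10=C11 geometry, the other two alkenes being deactivated by Br and by the allylic silyloxy group.

Step 8
Reactants: 12 (2E,6E,10Z)-11-bromo-6-({[tert-butyl(dimethyl)silyl]oxy}methyl)-2,10-dimethylundeca-2,6,10-trien-1-ol
Product: 13 {[(2E,6Z)-7-bromo-2-[(3E)-5-bromo-4-methylpent-3-en-1-yl]-6-methylhepta-2,6-dien-1-yl]oxy}(tert-butyl)dimethylsilane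
Conditions: CBr4, PPh3, CH2Cl2, 0 °C
Reagents that add atoms: carbon tetrabromide BrC(Br)(Br)Br
Why: Appel bromination of a primary allylic alcohol, which proceeds without allylic transposition at 0 °C.

Step 9
Reactants: 13 {[(2E,6Z)-7-bromo-2-[(3E)-5-bromo-4-methylpent-3-en-1-yl]-6-methylhepta-2,6-dien-1-yl]oxy}(tert-butyl)dimethylsilane; 14 bis(4,4,5,5-tetramethyl-1,3,2-dioxaborolan-2-yl)methane
Product: 16 2-[(3E,7E,11Z)-12-bromo-7-({[tert-butyl(dimethyl)silyl]oxy}methyl)-3,11-dimethyldodeca-3,7,11-trien-1-yl]-4,4,5,5-tetramethyl-1,3,2-dioxaborolane, via sodium borylmethanide 15 (not isolated)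
Conditions: 14 (1.5 equiv), NaOt-Bu, THF, rt
Reagents that add atoms: none
Why: deborylative alkylation, in which tert-butoxide removes one boron of the geminal bis(boronate) and the resulting α-boryl carbanion displaces the unhindered primary allylic bromide by SN2 to give the homoallylic boronic ester.

Step 10
Reactants: 16 2-[(3E,7E,11Z)-12-bromo-7-({[tert-butyl(dimethyl)silyl]oxy}methyl)-3,11-dimethyldodeca-3,7,11-trien-1-yl]-4,4,5,5-tetramethyl-1,3,2-dioxaborolane; 17 vinylmagnesium chloride
Product: 19 2-[(1R,3Z,7E,11E)-8-({[tert-butyl(dimethyl)silyl]oxy}methyl)-4,12-dimethylcyclotetradeca-3,7,11-trien-1-yl]-4,4,5,5-tetramethyl-1,3,2-dioxaborolane, via vinyl boronate complex 18 (not isolated)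
Conditions: 17 (1.05 equiv), NaOTf (2 equiv), THF, 0 °C → rt; then syringe-pump addition over 12 h to Pd(OAc)2 (5 mol%), Mandyphos (6 mol%, antipode per the assumption), THF, 60 °C, final concentration about 2 mM
Reagents that add atoms: none
Why: Proposed new method: the vinyl Grignard reagent converts the terminal boronic ester into the vinyl boronate complex 18, Pd(0) inserts into the (Z)-alkenyl C–Br bond at the other chain end, the cationic alkenyl–Pd(II) centre (bromide removed as NaBr) binds the B-vinyl group and induces a 1,2-metallate shift in which C13 migrates from boron to C14 anti to palladium, and C(sp3)–C(sp2) reductive elimination then forms the C1–C2 bond. The closest known reaction type is the intermolecular Pd/Mandyphos-catalysed enantioselective conjunctive cross-coupling of vinyl boronate complexes with alkenyl and aryl (pseudo)halides, here proposed between the two ends of one chain. The 14-membered carbocycle, the only ring, is closed in an endo mode: palladium adds to the terminal vinyl carbon to give a 16-membered cycle containing B and Pd, which contracts to a 15-membered palladacycle when boron is extruded by the 1,2-shift and to the 14-membered ring on reductive elimination. The new stereocentre C14 is under catalyst control: the planar-chiral diphosphine selects the face of the vinyl group that palladium binds, and the anti migration transmits this to C14, which keeps boron for the later side-chain attachment. The step needs ring closure over oligomerisation, served by slow addition at high dilution and by a 12-carbon tether pre-bent by two chain-cis trisubstituted alkenes, and metallate shift over direct B-to-Pd transfer of vinyl or alkyl, served by the wide-bite-angle ligand and the non-coordinating triflate counter-ion. The (Z)-geometry at C2=C3 should be retained because oxidative addition and reductive elimination at the alkenyl carbon are stereoretentive, and the trisubstituted alkenes of the tether are too hindered to compete with the monosubstituted B-vinyl group for palladium.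

Step 11
Reactants: 20 but-2-yn-1-ol
Product: 22 (2Z)-3-iodobut-2-en-1-ol, via cyclic alkenylaluminate 21 (not isolated)
Conditions: Red-Al (1.5 equiv), THF, 0 °C → rt; then I2, THF, −78 → 0 °C
Reagents that add atoms: iodine II
Why: hydroxyl-directed trans-hydroalumination of the propargylic alcohol places Al on C3 cis to CH2O in a five-membered aluminate, and iodinolysis with retention gives the (Z)-iodide.

Step 12
Reactants: 22 (2Z)-3-iodobut-2-en-1-ol
Product: 23 (2Z)-1-bromo-3-iodobut-2-ene
Conditions: PBr3 (0.4 equiv), Et2O, 0 °C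
Reagents that add atoms: phosphorus tribromide BrP(Br)Br
Why: SN2 bromination of a primary allylic alcohol with PBr3, which does not touch the alkenyl iodide.

Step 13
Reactants: 23 (2Z)-1-bromo-3-iodobut-2-ene; 24 (2-methylprop-1-en-1-yl)magnesium bromide
Product: 25 (2Z)-2-iodo-6-methylhepta-2,5-diene
Conditions: CuI (10 mol%), THF, −30 → 0 °C
Reagents that add atoms: none
Why: Cu-catalysed SN2 coupling of an alkenyl Grignard reagent with a primary allylic bromide, the hindered iodine-bearing γ-carbon disfavouring SN2' and the alkenyl iodide being inert to the Grignard reagent at low temperature.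

Step 14
Reactants: 25 (2Z)-2-iodo-6-methylhepta-2,5-diene; 19 2-[(1R,3Z,7E,11E)-8-({[tert-butyl(dimethyl)silyl]oxy}methyl)-4,12-dimethylcyclotetradeca-3,7,11-trien-1-yl]-4,4,5,5-tetramethyl-1,3,2-dioxaborolane
Product: 29 tert-butyl{[(1E,5Z,8R,11E)-5,11-dimethyl-8-[(2E)-6-methylhepta-2,5-dien-2-yl]cyclotetradeca-1,5,11-trien-1-yl]methoxy}dimethylsilane, via alkenyllithium 26 (not isolated), via alkenyl boronate complex 27 (not isolated), via β-iodo boronic ester 28 (not isolated)
Conditions: 25 (1.5 equiv), t-BuLi (3.0 equiv), THF, −78 °C; then 19, −78 → 0 °C; then I2, THF, −78 °C; then NaOMe, MeOH, −78 °C → rt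
Reagents that add atoms: none
Why: Zweifel olefination, in which I–Li exchange gives the configurationally stable alkenyllithium, its boronate complex undergoes iodonium-induced stereospecific 1,2-migration of C14 (retention at C14), and methoxide-induced anti elimination of B and I converts the Li-cis-to-chain alkenyl unit into the (E)-C15=C16 alkene.

Step 15
Reactants: 29 tert-butyl{[(1E,5Z,8R,11E)-5,11-dimethyl-8-[(2E)-6-methylhepta-2,5-dien-2-yl]cyclotetradeca-1,5,11-trien-1-yl]methoxy}dimethylsilane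
Product: 30 [(1E,5Z,8R,11E)-5,11-dimethyl-8-[(2E)-6-methylhepta-2,5-dien-2-yl]cyclotetradeca-1,5,11-trien-1-yl]methanol
Conditions: TBAF, THF, 0 °C → rt
Reagents that add atoms: none
Why: fluoride cleavage of the primary silyl ether, which leaves the skipped polyene and the allylic stereocentre untouched.

**Compound list**

1 | pent-4-yn-1-ol | C#CCCCO | starting material
2 | (E)-alkenylalane: dimethyl{(1E)-5-[(dimethylalumanyl)oxy]-2-methylpent-1-en-1-yl}alumane (Al cis to Me) | C[Al](C)/C=C(\C)CCCO[Al](C)C | intermediate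
3 | cyclic (Z)-alkenylalane: O–Al chelate with Al on the alkene carbon cis to the chain (2,4-dimethyl-2,5,6,7-tetrahydro-1,2-oxaluminepine) | C[Al]1OCCC/C(C)=C\1 | intermediate
4 | (4Z)-5-bromo-4-methylpent-4-en-1-ol | Br/C=C(/C)CCCO | intermediate
5 | (4Z)-5-bromo-4-methylpent-4-enal | Br/C=C(/C)CCC=O | intermediate
6 | triethyl phosphonoacetate | CCOC(=O)CP(=O)(OCC)OCC | starting material
7 | 5-bromo-2-methylpent-2-ene | CC(C)=CCCBr | starting material
8 | ethyl 2-(diethoxyphosphoryl)-6-methylhept-5-enoate (racemic) | CCOC(=O)C(CCC=C(C)C)P(=O)(OCC)OCC | intermediate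
9 | ethyl (2E,6Z)-7-bromo-6-methyl-2-(4-methylpent-3-en-1-yl)hepta-2,6-dienoate | Br/C=C(/C)CC/C=C(/C(=O)OCC)CCC=C(C)C | intermediate
10 | (2E,6Z)-7-bromo-6-methyl-2-(4-methylpent-3-en-1-yl)hepta-2,6-dien-1-ol | Br/C=C(/C)CC/C=C(/CO)CCC=C(C)C | intermediate
11 | {[(2E,6Z)-7-bromo-6-methyl-2-(4-methylpent-3-en-1-yl)hepta-2,6-dien-1-yl]oxy}(tert-butyl)dimethylsilane | Br/C=C(/C)CC/C=C(/CO[Si](C)(C)C(C)(C)C)CCC=C(C)C | intermediate
12 | (2E,6E,10Z)-11-bromo-6-({[tert-butyl(dimethyl)silyl]oxy}methyl)-2,10-dimethylundeca-2,6,10-trien-1-ol | Br/C=C(/C)CC/C=C(/CO[Si](C)(C)C(C)(C)C)CC/C=C(\C)CO | intermediate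
13 | {[(2E,6Z)-7-bromo-2-[(3E)-5-bromo-4-methylpent-3-en-1-yl]-6-methylhepta-2,6-dien-1-yl]oxy}(tert-butyl)dimethylsilane | Br/C=C(/C)CC/C=C(/CO[Si](C)(C)C(C)(C)C)CC/C=C(\C)CBr | intermediate
14 | bis(4,4,5,5-tetramethyl-1,3,2-dioxaborolan-2-yl)methane | CC1(C)OB(CB2OC(C)(C)C(C)(C)O2)OC1(C)C | starting material
15 | sodium (4,4,5,5-tetramethyl-1,3,2-dioxaborolan-2-yl)methanide | [Na+].[CH2-]B1OC(C)(C)C(C)(C)O1 | intermediate
16 | 2-[(3E,7E,11Z)-12-bromo-7-({[tert-butyl(dimethyl)silyl]oxy}methyl)-3,11-dimethyldodeca-3,7,11-trien-1-yl]-4,4,5,5-tetramethyl-1,3,2-dioxaborolane | Br/C=C(/C)CC/C=C(/CO[Si](C)(C)C(C)(C)C)CC/C=C(\C)CCB1OC(C)(C)C(C)(C)O1 | intermediate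
17 | vinylmagnesium chloride | C=C[Mg]Cl | starting material
18 | chloromagnesium ethenyl boronate complex of 16 (boron carries pinacolate, vinyl and the C13 chain) | Br/C=C(/C)CC/C=C(/CO[Si](C)(C)C(C)(C)C)CC/C=C(\C)CC[B-]1(C=C)OC(C)(C)C(C)(C)O1.[Mg+2].[Cl-] | intermediate
19 | 2-[(1R,3Z,7E,11E)-8-({[tert-butyl(dimethyl)silyl]oxy}methyl)-4,12-dimethylcyclotetradeca-3,7,11-trien-1-yl]-4,4,5,5-tetramethyl-1,3,2-dioxaborolane | CC1(C)OB(OC1(C)C)[C@H]2C/C=C(/C)CC/C=C(/CO[Si](C)(C)C(C)(C)C)CC/C=C(\C)CC2 | intermediate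
20 | but-2-yn-1-ol | CC#CCO | starting material
21 | sodium cyclic (Z)-alkenylaluminate (five-membered O–Al–C ring, Al on the methyl-bearing alkene carbon, two 2-methoxyethoxy groups on Al) | [Na+].CC1=CCO[Al-]1(OCCOC)OCCOC | intermediate
22 | (2Z)-3-iodobut-2-en-1-ol | OC/C=C(/C)I | intermediate
23 | (2Z)-1-bromo-3-iodobut-2-ene | BrC/C=C(/C)I | intermediate
24 | (2-methylprop-1-en-1-yl)magnesium bromide | CC(C)=C[Mg]Br | starting material
25 | (2Z)-2-iodo-6-methylhepta-2,5-diene | CC(C)=CC/C=C(/C)I | intermediate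
26 | 6-methylhepta-2,5-dien-2-yllithium with Li cis to the C4 chain (geometry of 25 retained) | CC(C)=CC/C=C(/C)[Li] | intermediate
27 | lithium boronate complex of 19 carrying the 6-methylhepta-2,5-dien-2-yl group on boron (B cis to the chain CH2; C14 R) | [Li+].CC(C)=CC/C=C(/C)[B-]1(OC(C)(C)C(C)(C)O1)[C@H]2C/C=C(/C)CC/C=C(/CO[Si](C)(C)C(C)(C)C)CC/C=C(\C)CC2 | intermediate
28 | β-iodo boronic ester from anti addition of C14 and I across the alkene of 27 (C15 carries B, Me and C14; C16 carries I) | CC(C)=CC[C@@H](I)[C@@](C)(B1OC(C)(C)C(C)(C)O1)[C@H]2C/C=C(/C)CC/C=C(/CO[Si](C)(C)C(C)(C)C)CC/C=C(\C)CC2 | intermediate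
29 | tert-butyl{[(1E,5Z,8R,11E)-5,11-dimethyl-8-[(2E)-6-methylhepta-2,5-dien-2-yl]cyclotetradeca-1,5,11-trien-1-yl]methoxy}dimethylsilane | CC(C)=CC/C=C(\C)[C@H]1C/C=C(/C)CC/C=C(/CO[Si](C)(C)C(C)(C)C)CC/C=C(\C)CC1 | intermediate
30 | [(1E,5Z,8R,11E)-5,11-dimethyl-8-[(2E)-6-methylhepta-2,5-dien-2-yl]cyclotetradeca-1,5,11-trien-1-yl]methanol | CC(C)=CC/C=C(\C)[C@H]1C/C=C(/C)CC/C=C(/CO)CC/C=C(\C)CC1 | target

**Step count and risks**

Total step count: 15. Longest linear sequence: 11 steps (steps 1, 2, 4–10, 14, 15, from pent-4-yn-1-ol).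

Steps most likely to fail:

Step 10 (proposed new method). Intermolecular coupling may outpace ring closure and give oligomers; vinyl or alkyl may pass directly from boron to palladium without the metallate shift; facial discrimination may be weak in the macrocyclic transition state. The fallback uses known reaction types, sets out from 13 and returns at 19. Cu-catalysed SN2 coupling of 13 with allylmagnesium bromide (Li2CuCl4 cat., THF, −78 °C) should give the terminal alkene tert-butyl{[(2E,6Z)-7-bromo-6-methyl-2-[(3E)-4-methylocta-3,7-dien-1-yl]hepta-2,6-dien-1-yl]oxy}dimethylsilane F1. Pt-catalysed enantioselective diboration of its only monosubstituted alkene (B2pin2, Pt(dba)3, TADDOL-derived phosphonite of the antipode that gives S, THF, 60 °C) should give the vicinal bis(boronate) 2,2'-[(2S,5E,9E,13Z)-14-bromo-9-({[tert-butyl(dimethyl)silyl]oxy}methyl)-5,13-dimethyltetradeca-5,9,13-triene-1,2-diyl]bis(4,4,5,5-tetramethyl-1,3,2-dioxaborolane) F2. An intramolecular Suzuki–Miyaura coupling that engages only the primary C–B bond (Pd(OAc)2, RuPhos, KOH, THF/H2O, 70 °C, high dilution) then closes the same C1–C2 bond and delivers 19.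

Step 14. Boronate-complex formation between the ring-bound secondary boronic ester and the α-branched alkenyllithium may be slow or incomplete, iodine may attack ring alkenes, and a competing syn-elimination channel would erode the alkene geometry. The fallback sets out from 19 and returns at 29. Matteson homologation (CH2Cl2, n-BuLi, THF, −100 °C → rt) should give the α-chloro boronic ester 2-{chloro[(1R,3Z,7E,11E)-8-({[tert-butyl(dimethyl)silyl]oxy}methyl)-4,12-dimethylcyclotetradeca-3,7,11-trien-1-yl]methyl}-4,4,5,5-tetramethyl-1,3,2-dioxaborolane F3 (epimers at CHCl). Oxidation (NaBO3·4H2O, THF/H2O) should give the aldehyde (1R,3Z,7E,11E)-8-({[tert-butyl(dimethyl)silyl]oxy}methyl)-4,12-dimethylcyclotetradeca-3,7,11-triene-1-carbaldehyde F4. Ohira–Bestmann alkynylation (K2CO3, MeOH, 0 °C) should give the alkyne tert-butyl{[(1E,5Z,8R,11E)-8-ethynyl-5,11-dimethylcyclotetradeca-1,5,11-trien-1-yl]methoxy}dimethylsilane F5. Zr-catalysed carboalumination (Me3Al, Cp2ZrCl2, CH2Cl2) should give the (E)-alkenylalane dimethyl{(1E)-2-[(1R,3Z,7E,11E)-8-({[tert-butyl(dimethyl)silyl]oxy}methyl)-4,12-dimethylcyclotetradeca-3,7,11-trien-1-yl]prop-1-en-1-yl}alumane F6, and Pd(PPh3)4-catalysed coupling of this alane with 1-bromo-3-methylbut-2-ene gives 29 with Me cis to the new allylic CH2.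

Step 7. Over-oxidation to the enal, attack at other allylic positions, or low conversion may occur. The fallback sets out from 11 and returns at 12. Bromohydrin formation at the terminal, most electron-rich alkene (NBS, THF/H2O, 0 °C) should give (6E,10Z)-3,11-dibromo-6-({[tert-butyl(dimethyl)silyl]oxy}methyl)-2,10-dimethylundeca-6,10-dien-2-ol F7. Base (K2CO3, MeOH) closes it to the epoxide tert-butyl{[(2E,6Z)-7-bromo-2-[2-(3,3-dimethyloxiran-2-yl)ethyl]-6-methylhepta-2,6-dien-1-yl]oxy}dimethylsilane F8. Periodic acid cleavage (H5IO6, THF/Et2O) should give the aldehyde (4E,8Z)-9-bromo-4-({[tert-butyl(dimethyl)silyl]oxy}methyl)-8-methylnona-4,8-dienal F9. Wittig olefination with Ph3P=C(Me)CO2Et (CH2Cl2, rt) should give the enoate ethyl (2E,6E,10Z)-11-bromo-6-({[tert-butyl(dimethyl)silyl]oxy}methyl)-2,10-dimethylundeca-2,6,10-trienoate F10, and DIBAL-H reduction (CH2Cl2, −78 °C) gives 12.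

Further compounds
F1 | step 10 | tert-butyl{[(2E,6Z)-7-bromo-6-methyl-2-[(3E)-4-methylocta-3,7-dien-1-yl]hepta-2,6-dien-1-yl]oxy}dimethylsilane | Br/C=C(/C)CC/C=C(/CO[Si](C)(C)C(C)(C)C)CC/C=C(\C)CCC=C
F2 | step 10 | 2,2'-[(2S,5E,9E,13Z)-14-bromo-9-({[tert-butyl(dimethyl)silyl]oxy}methyl)-5,13-dimethyltetradeca-5,9,13-triene-1,2-diyl]bis(4,4,5,5-tetramethyl-1,3,2-dioxaborolane) | Br/C=C(/C)CC/C=C(/CO[Si](C)(C)C(C)(C)C)CC/C=C(\C)CC[C@H](CB1OC(C)(C)C(C)(C)O1)B1OC(C)(C)C(C)(C)O1
F3 | step 14 | 2-{chloro[(1R,3Z,7E,11E)-8-({[tert-butyl(dimethyl)silyl]oxy}methyl)-4,12-dimethylcyclotetradeca-3,7,11-trien-1-yl]methyl}-4,4,5,5-tetramethyl-1,3,2-dioxaborolane | ClC(B1OC(C)(C)C(C)(C)O1)[C@H]1C/C=C(/C)CC/C=C(/CO[Si](C)(C)C(C)(C)C)CC/C=C(\C)CC1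
F4 | step 14 | (1R,3Z,7E,11E)-8-({[tert-butyl(dimethyl)silyl]oxy}methyl)-4,12-dimethylcyclotetradeca-3,7,11-triene-1-carbaldehyde | O=C[C@H]1C/C=C(/C)CC/C=C(/CO[Si](C)(C)C(C)(C)C)CC/C=C(\C)CC1
F5 | step 14 | tert-butyl{[(1E,5Z,8R,11E)-8-ethynyl-5,11-dimethylcyclotetradeca-1,5,11-trien-1-yl]methoxy}dimethylsilane | C#C[C@H]1C/C=C(/C)CC/C=C(/CO[Si](C)(C)C(C)(C)C)CC/C=C(\C)CC1
F6 | step 14 | dimethyl{(1E)-2-[(1R,3Z,7E,11E)-8-({[tert-butyl(dimethyl)silyl]oxy}methyl)-4,12-dimethylcyclotetradeca-3,7,11-trien-1-yl]prop-1-en-1-yl}alumane | C[Al](C)/C=C(\C)[C@H]1C/C=C(/C)CC/C=C(/CO[Si](C)(C)C(C)(C)C)CC/C=C(\C)CC1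
F7 | step 7 | (6E,10Z)-3,11-dibromo-6-({[tert-butyl(dimethyl)silyl]oxy}methyl)-2,10-dimethylundeca-6,10-dien-2-ol (racemic) | Br/C=C(/C)CC/C=C(/CO[Si](C)(C)C(C)(C)C)CCC(Br)C(C)(C)O
F8 | step 7 | tert-butyl{[(2E,6Z)-7-bromo-2-[2-(3,3-dimethyloxiran-2-yl)ethyl]-6-methylhepta-2,6-dien-1-yl]oxy}dimethylsilane (racemic) | Br/C=C(/C)CC/C=C(/CO[Si](C)(C)C(C)(C)C)CCC1OC1(C)C
F9 | step 7 | (4E,8Z)-9-bromo-4-({[tert-butyl(dimethyl)silyl]oxy}methyl)-8-methylnona-4,8-dienal | Br/C=C(/C)CC/C=C(/CO[Si](C)(C)C(C)(C)C)CCC=O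
F10 | step 7 | ethyl (2E,6E,10Z)-11-bromo-6-({[tert-butyl(dimethyl)silyl]oxy}methyl)-2,10-dimethylundeca-2,6,10-trienoate | Br/C=C(/C)CC/C=C(/CO[Si](C)(C)C(C)(C)C)CC/C=C(\C)C(=O)OCC
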